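**Plan**
- Retrosynthesis: the ring C hydroxyquinone goes back to an 11,12,14-trimethoxyarene, C6 receives a removable 2-(trimethylsilyl)ethyl ester, and ring B is cut at C5–C6.
- Enabling feature: C5 of ring B is the allylic carbon of the isopropenyl group (C4, C18, C19) and lies β to the C7 aryl ketone, so C5–C6 joins a 2-methylallyl terminus to the C6 enolate carbon.
- Further cuts: C6–CO2R and C7–C8 (two acylations), the C1–C3 ester arm (from an allyl group on C10), C4=C5 (Wittig), C9–C10 (ortho-lithiation, then one-carbon homologation), C13–isopropyl.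
- Forward order: the hexasubstituted ring C is made first, the open chain is assembled on C10, ring B closes last by palladium allylation, and ring C is then oxidised to the hydroxyquinone.
- Stereochemistry: C10 comes from a chiral-phosphate/palladium/amine α-allylation of a 2-arylpropanal; C5 comes from the chiral ligand on palladium in the ring closure, set relative to C10; the C6 centre is transient.

Key step: step 15

Remark: abietane numbering is used for positions; the step-14 acylating agent is assumed to be made in one operation from 1,1'-carbonyldiimidazole and 2-(trimethylsilyl)ethanol, and the acid antipode in step 7 and the ligand antipode in step 15 are written as the ones expected to be matched, the mirror-image catalysts being used otherwise.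

**Step 1**
Reactants: 1 1,2,4-trimethoxybenzene; 2 acetone
Product: 4 2-(2,3,6-trimethoxyphenyl)propan-2-ol, via aryllithium 3 (not isolated)
Conditions: n-BuLi, THF, 0 °C → rt; acetone, −78 °C → rt; H2O
Reagents that add atoms: none
Why: Directed ortho-lithiation takes place at the ring position flanked by two methoxy groups (the future C13), and the aryllithium adds to the ketone (1,2-addition).

**Step 2**
Reactants: 4 2-(2,3,6-trimethoxyphenyl)propan-2-ol
Product: 5 1,2,4-trimethoxy-3-(propan-2-yl)benzene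
Conditions: Et3SiH, CF3CO2H, CH2Cl2, 0 °C → rt
Reagents that add atoms: none
Why: Ionic hydrogenation, in which the tertiary benzylic cation stabilised by two ortho methoxy groups is reduced by hydride transfer from the silane.

**Step 3**
Reactants: 5 1,2,4-trimethoxy-3-(propan-2-yl)benzene
Product: 6 1-bromo-2,4,5-trimethoxy-3-(propan-2-yl)benzene
Conditions: NBS (1.0 equiv), MeCN, 0 °C
Reagents that add atoms: N-bromosuccinimide, O=C1CCC(=O)N1Br
Why: Electrophilic aromatic bromination is expected at C8, which is ortho to the C14 methoxy group and para to the C12 methoxy group, whereas C9 has only one oxygen donor in an ortho or para position.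

**Step 4**
Reactants: 6 1-bromo-2,4,5-trimethoxy-3-(propan-2-yl)benzene
Product: 8 1-[2-bromo-3,5,6-trimethoxy-4-(propan-2-yl)phenyl]ethan-1-one, via aryllithium 7 (not isolated)
Conditions: LiN(i-Pr)2, THF, −78 °C; MeC(O)N(OMe)Me, −78 °C; H2O
Reagents that add atoms: N-methoxy-N-methylacetamide, CC(=O)N(C)OC
Why: The only ring hydrogen left (C9) lies between bromine and the C11 methoxy group and is removed by the amide base at −78 °C (directed ortho-metalation, below the temperature of aryne formation), and the aryllithium is acetylated through the chelated tetrahedral adduct of the N-methoxy-N-methylamide.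

**Step 5**
Reactants: 8 1-[2-bromo-3,5,6-trimethoxy-4-(propan-2-yl)phenyl]ethan-1-one
Product: 9 2-[2-bromo-3,5,6-trimethoxy-4-(propan-2-yl)phenyl]-2-methyloxirane (racemic)
Conditions: Me3SI, KOt-Bu, DMSO–THF, 0 °C → rt
Reagents that add atoms: trimethylsulfonium iodide, C[S+](C)C.[I-]
Why: Corey–Chaykovsky epoxidation, in which the small sulfonium ylide adds to the twisted, hindered ketone and the betaine closes to the oxirane.

**Step 6**
Reactants: 9 2-[2-bromo-3,5,6-trimethoxy-4-(propan-2-yl)phenyl]-2-methyloxirane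
Product: 10 2-[2-bromo-3,5,6-trimethoxy-4-(propan-2-yl)phenyl]propanal (racemic)
Conditions: BF3·OEt2 (10 mol %), CH2Cl2, −78 → −20 °C
Reagents that add atoms: none
Why: Meinwald rearrangement, in which Lewis-acid opening at the tertiary benzylic carbon is followed by a 1,2-hydride shift from the CH2 group to give the aldehyde; its stereocentre is erased in the next step.

**Step 7**
Reactants: 10 2-[2-bromo-3,5,6-trimethoxy-4-(propan-2-yl)phenyl]propanal; 11 prop-2-en-1-ol (allyl alcohol)
Product: 12 (2R)-2-[2-bromo-3,5,6-trimethoxy-4-(propan-2-yl)phenyl]-2-methylpent-4-enal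
Conditions: Pd(PPh3)4 (3 mol %), (S)-TRIP [3,3'-bis(2,4,6-triisopropylphenyl)-1,1'-binaphthyl-2,2'-diyl hydrogen phosphate] (5 mol %), Ph2CHNH2 (40 mol %), 5 Å MS, toluene, 40 °C; then 2 M HCl
Reagents that add atoms: none
Why: Counter-anion-directed asymmetric α-allylation of an α-branched aldehyde (Tsuji–Trost allylation of the achiral enamine formed from racemic 10), in which the chiral phosphate bridges the enamine N–H and the cationic allylpalladium fragment and so selects the enamine face that sets the C10 quaternary centre; the electron-rich, hindered aryl bromide should not add oxidatively to the phosphine-ligated zerovalent palladium at 40 °C.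

**Step 8**
Reactants: 12 (2R)-2-[2-bromo-3,5,6-trimethoxy-4-(propan-2-yl)phenyl]-2-methylpent-4-enal; 13 2-(triphenyl-λ5-phosphanylidene)propanal
Product: 14 (2E,4S)-4-[2-bromo-3,5,6-trimethoxy-4-(propan-2-yl)phenyl]-2,4-dimethylhepta-2,6-dienal
Conditions: toluene, 110 °C
Reagents that add atoms: none
Why: Wittig olefination of the non-enolisable aldehyde with a stabilised formyl ylide, which should give the (E)-2-methylenal (C4=C5) under thermodynamic control; the descriptor at C10 changes only because the substituent priorities change.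

**Step 9**
Reactants: 14 (2E,4S)-4-[2-bromo-3,5,6-trimethoxy-4-(propan-2-yl)phenyl]-2,4-dimethylhepta-2,6-dienal
Product: 15 (2E,4S)-4-[2-bromo-3,5,6-trimethoxy-4-(propan-2-yl)phenyl]-2,4-dimethylhepta-2,6-dien-1-ol
Conditions: NaBH4, CeCl3·7H2O, MeOH, 0 °C
Reagents that add atoms: none
Why: Luche 1,2-reduction of the enal to the primary allylic alcohol, leaving the aryl bromide and both alkenes untouched.

**Step 10**
Reactants: 15 (2E,4S)-4-[2-bromo-3,5,6-trimethoxy-4-(propan-2-yl)phenyl]-2,4-dimethylhepta-2,6-dien-1-ol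
Product: 17 1-{2-[(2E,4S)-1-hydroxy-2,4-dimethylhepta-2,6-dien-4-yl]-3,4,6-trimethoxy-5-(propan-2-yl)phenyl}ethan-1-one, via dilithio species 16 (not isolated)
Conditions: n-BuLi (1.0 equiv), THF, −78 °C; t-BuLi (2.1 equiv), −78 °C; MeC(O)N(OMe)Me, −78 → 0 °C; H2O
Reagents that add atoms: N-methoxy-N-methylacetamide, CC(=O)N(C)OC
Why: After the hydroxyl group is deprotonated, bromine–lithium exchange gives the C8 aryllithium, which is acetylated by the N-methoxy-N-methylamide without over-addition; at −78 °C the exchange and acylation should outrun 5-exo carbolithiation of the allyl group, and no ester or carbonate is yet present.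

**Step 11**
Reactants: 17 1-{2-[(2E,4S)-1-hydroxy-2,4-dimethylhepta-2,6-dien-4-yl]-3,4,6-trimethoxy-5-(propan-2-yl)phenyl}ethan-1-one
Product: 18 (2E,4S)-4-[2-acetyl-3,5,6-trimethoxy-4-(propan-2-yl)phenyl]-2,4-dimethylhepta-2,6-dien-1-yl methyl carbonate
Conditions: ClCO2Me, pyridine, CH2Cl2, 0 °C
Reagents that add atoms: methyl chloroformate, COC(=O)Cl
Why: O-Acylation of the primary allylic alcohol installs the carbonate leaving group for the palladium step, the hindered ketone being inert.

**Step 12**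
Reactants: 18 (2E,4S)-4-[2-acetyl-3,5,6-trimethoxy-4-(propan-2-yl)phenyl]-2,4-dimethylhepta-2,6-dien-1-yl methyl carbonate
Product: 20 (2E,4S)-4-[2-acetyl-3,5,6-trimethoxy-4-(propan-2-yl)phenyl]-7-hydroxy-2,4-dimethylhept-2-en-1-yl methyl carbonate, via alkylborane 19 (not isolated)
Conditions: 9-BBN, THF, 0 °C → rt; NaBO3·4H2O, H2O, rt
Reagents that add atoms: sodium perborate tetrahydrate, [Na+].[O-]OB=O.O.O.O.O
Why: Anti-Markovnikov hydroboration–oxidation, in which the bulky borane selects the monosubstituted alkene over the trisubstituted one and over the twisted, doubly ortho-substituted ketone, and the mild perborate oxidation spares the carbonate.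

**Step 13**
Reactants: 20 (2E,4S)-4-[2-acetyl-3,5,6-trimethoxy-4-(propan-2-yl)phenyl]-7-hydroxy-2,4-dimethylhept-2-en-1-yl methyl carbonate
Product: 22 methyl (4S,5E)-4-[2-acetyl-3,5,6-trimethoxy-4-(propan-2-yl)phenyl]-7-[(methoxycarbonyl)oxy]-4,6-dimethylhept-5-enoate, via carboxylic acid 21 (not isolated)
Conditions: TEMPO (20 mol %), PhI(OAc)2, MeCN–H2O, rt; then Me3SiCHN2, toluene–MeOH, 0 °C
Reagents that add atoms: water, O; (trimethylsilyl)diazomethane, C[Si](C)(C)C=[N+]=[N-]
Why: Oxoammonium-mediated oxidation takes the primary alcohol through the aldehyde hydrate to the acid, which is then O-methylated by the diazoalkane; the fully substituted arene offers no position for side reactions.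

**Step 14**
Reactants: 22 methyl (4S,5E)-4-[2-acetyl-3,5,6-trimethoxy-4-(propan-2-yl)phenyl]-7-[(methoxycarbonyl)oxy]-4,6-dimethylhept-5-enoate
Product: 24 methyl (4S,5E)-7-[(methoxycarbonyl)oxy]-4,6-dimethyl-4-[2,3,5-trimethoxy-4-(propan-2-yl)-6-{3-oxo-3-[2-(trimethylsilyl)ethoxy]propanoyl}phenyl]hept-5-enoate, via lithium enolate 23 (not isolated)
Conditions: LiN(SiMe3)2 (2.2 equiv), THF, −78 °C; 2-(trimethylsilyl)ethyl 1H-imidazole-1-carboxylate, −78 → −20 °C; H2O
Reagents that add atoms: 2-(trimethylsilyl)ethyl 1H-imidazole-1-carboxylate, C[Si](C)(C)CCOC(=O)n1ccnc1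
Why: Crossed Claisen-type C-acylation, in which the methyl ketone is deprotonated in preference to the less acidic ester α-CH2, the enolate is acylated at carbon by the imidazole carboxylate, and the second equivalent of base holds the product as its enolate.

**Step 15**
Reactants: 24 methyl (4S,5E)-7-[(methoxycarbonyl)oxy]-4,6-dimethyl-4-[2,3,5-trimethoxy-4-(propan-2-yl)-6-{3-oxo-3-[2-(trimethylsilyl)ethoxy]propanoyl}phenyl]hept-5-enoate
Product: 25 2-(trimethylsilyl)ethyl (2R,3S,4S)-5,6,8-trimethoxy-4-(3-methoxy-3-oxopropyl)-4-methyl-1-oxo-7-(propan-2-yl)-3-(prop-1-en-2-yl)-1,2,3,4-tetrahydronaphthalene-2-carboxylate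
Conditions: Pd2(dba)3·CHCl3 (2.5 mol %), (1R,2R)-N,N'-bis[2-(diphenylphosphanyl)benzoyl]cyclohexane-1,2-diamine (7.5 mol %), CH2Cl2, rt
Reagents that add atoms: none
Why: The zerovalent palladium–ligand complex ionises the allylic methyl carbonate (CO2 and methoxide leave, and methoxide deprotonates the β-keto ester) to a 2-methyl-π-allyl cation spanning C5, C4 and the former carbinol carbon, and the soft C6 enolate attacks C5 on the face opposite the metal, forming C5–C6 and leaving C4=CH2 as the isopropenyl group; the closest known reaction type is the intramolecular Tsuji–Trost allylic alkylation of β-keto esters that gives 2-alkenyl carbocycles under chiral bisphosphine control. Ring B closes in the 6-exo mode, since attack at the distal CH2 terminus would need an 8-endo ring. C5 is controlled by the chiral ligand, which decides which of the two diastereomeric π-allyl complexes (interconverting by π–σ–π exchange at the unsubstituted terminus) is attacked, because methyl and the ester arm on the fixed C10 centre differentiate the faces only weakly. C6 settles trans to the isopropenyl group by enolisation and is removed in step 16. The step needs carbon over oxygen alkylation (both would give six-membered rings) and internal over terminal attack: an O-allyl enol ether is itself an allylic electrophile that re-ionises and funnels to the ketone, and ring size secures the regiochemistry. The methyl ester and the aryl ethers are spectators under these neutral conditions.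

**Step 16**
Reactants: 25 2-(trimethylsilyl)ethyl (2R,3S,4S)-5,6,8-trimethoxy-4-(3-methoxy-3-oxopropyl)-4-methyl-1-oxo-7-(propan-2-yl)-3-(prop-1-en-2-yl)-1,2,3,4-tetrahydronaphthalene-2-carboxylate
Product: 27 methyl 3-[(1S,2S)-5,7,8-trimethoxy-1-methyl-4-oxo-6-(propan-2-yl)-2-(prop-1-en-2-yl)-1,2,3,4-tetrahydronaphthalen-1-yl]propanoate, via β-keto acid 26 (not isolated)
Conditions: Bu4NF, THF, rt → 45 °C; AcOH
Reagents that add atoms: none
Why: Fluoride attacks silicon and the ester fragments to ethene, Me3SiF and the β-keto carboxylate, which decarboxylates on gentle warming; C5 and C10 carry no acidic hydrogen and the methyl ester is not touched.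

**Step 17**
Reactants: 27 methyl 3-[(1S,2S)-5,7,8-trimethoxy-1-methyl-4-oxo-6-(propan-2-yl)-2-(prop-1-en-2-yl)-1,2,3,4-tetrahydronaphthalen-1-yl]propanoate
Product: 28 methyl 3-[(1S,2S)-7-methoxy-1-methyl-4,5,8-trioxo-6-(propan-2-yl)-2-(prop-1-en-2-yl)-1,2,3,4,5,8-hexahydronaphthalen-1-yl]propanoate
Conditions: (NH4)2Ce(NO3)6 (3 equiv), MeCN–H2O, 0 °C
Reagents that add atoms: water, O
Why: Oxidative demethylation of the para-related C11 and C14 methoxy groups by tetravalent cerium gives the 1,4-quinone, the C12 methoxy group remaining as a vinylogous ester.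

**Step 18**
Reactants: 28 methyl 3-[(1S,2S)-7-methoxy-1-methyl-4,5,8-trioxo-6-(propan-2-yl)-2-(prop-1-en-2-yl)-1,2,3,4,5,8-hexahydronaphthalen-1-yl]propanoate
Product: 29 CNP0308749.1, methyl 3-[(1S,2S)-7-hydroxy-1-methyl-4,5,8-trioxo-6-(propan-2-yl)-2-(prop-1-en-2-yl)-1,2,3,4,5,8-hexahydronaphthalen-1-yl]propanoate
Conditions: K2CO3, MeOH–H2O (4:1), 0 °C → rt, argon; then 1 M HCl
Reagents that add atoms: water, O
Why: Addition–elimination of hydroxide at C12 of the vinylogous ester (β to the C14 carbonyl) releases methoxide and gives the hydroxyquinone as its unreactive anion, while the side-chain methyl ester should survive carbonate in methanol-rich medium.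

**Compound list**
1 | 1,2,4-trimethoxybenzene | COc1ccc(OC)c(OC)c1 | starting material
2 | acetone | CC(C)=O | starting material
3 | (2,3,6-trimethoxyphenyl)lithium | [Li]c1c(OC)ccc(OC)c1OC | intermediate
4 | 2-(2,3,6-trimethoxyphenyl)propan-2-ol | COc1ccc(OC)c(C(C)(C)O)c1OC | intermediate
5 | 1,2,4-trimethoxy-3-(propan-2-yl)benzene | COc1ccc(OC)c(C(C)C)c1OC | intermediate
6 | 1-bromo-2,4,5-trimethoxy-3-(propan-2-yl)benzene | COc1cc(Br)c(OC)c(C(C)C)c1OC | intermediate
7 | [2-bromo-3,5,6-trimethoxy-4-(propan-2-yl)phenyl]lithium | [Li]c1c(Br)c(OC)c(C(C)C)c(OC)c1OC | intermediate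
8 | 1-[2-bromo-3,5,6-trimethoxy-4-(propan-2-yl)phenyl]ethan-1-one | CC(=O)c1c(Br)c(OC)c(C(C)C)c(OC)c1OC | intermediate
9 | 2-[2-bromo-3,5,6-trimethoxy-4-(propan-2-yl)phenyl]-2-methyloxirane (racemic) | CC1(CO1)c1c(Br)c(OC)c(C(C)C)c(OC)c1OC | intermediate
10 | 2-[2-bromo-3,5,6-trimethoxy-4-(propan-2-yl)phenyl]propanal (racemic) | CC(C=O)c1c(Br)c(OC)c(C(C)C)c(OC)c1OC | intermediate
11 | prop-2-en-1-ol (allyl alcohol) | C=CCO | starting material
12 | (2R)-2-[2-bromo-3,5,6-trimethoxy-4-(propan-2-yl)phenyl]-2-methylpent-4-enal | Brc1c(OC)c(C(C)C)c(OC)c(OC)c1[C@@](C)(CC=C)C=O | intermediate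
13 | 2-(triphenyl-λ5-phosphanylidene)propanal | CC(C=O)=P(c1ccccc1)(c1ccccc1)c1ccccc1 | starting material
14 | (2E,4S)-4-[2-bromo-3,5,6-trimethoxy-4-(propan-2-yl)phenyl]-2,4-dimethylhepta-2,6-dienal | Brc1c(OC)c(C(C)C)c(OC)c(OC)c1[C@@](C)(CC=C)/C=C(\C)C=O | intermediate
15 | (2E,4S)-4-[2-bromo-3,5,6-trimethoxy-4-(propan-2-yl)phenyl]-2,4-dimethylhepta-2,6-dien-1-ol | Brc1c(OC)c(C(C)C)c(OC)c(OC)c1[C@@](C)(CC=C)/C=C(\C)CO | intermediate
16 | lithium (2E,4S)-4-[2-lithio-3,5,6-trimethoxy-4-(propan-2-yl)phenyl]-2,4-dimethylhepta-2,6-dien-1-olate | [Li]c1c(OC)c(C(C)C)c(OC)c(OC)c1[C@@](C)(CC=C)/C=C(\C)CO[Li] | intermediate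
17 | 1-{2-[(2E,4S)-1-hydroxy-2,4-dimethylhepta-2,6-dien-4-yl]-3,4,6-trimethoxy-5-(propan-2-yl)phenyl}ethan-1-one | CC(=O)c1c(OC)c(C(C)C)c(OC)c(OC)c1[C@@](C)(CC=C)/C=C(\C)CO | intermediate
18 | (2E,4S)-4-[2-acetyl-3,5,6-trimethoxy-4-(propan-2-yl)phenyl]-2,4-dimethylhepta-2,6-dien-1-yl methyl carbonate | CC(=O)c1c(OC)c(C(C)C)c(OC)c(OC)c1[C@@](C)(CC=C)/C=C(\C)COC(=O)OC | intermediate
19 | (2E,4S)-4-[2-acetyl-3,5,6-trimethoxy-4-(propan-2-yl)phenyl]-7-(9-borabicyclo[3.3.1]nonan-9-yl)-2,4-dimethylhept-2-en-1-yl methyl carbonate | CC(=O)c1c(OC)c(C(C)C)c(OC)c(OC)c1[C@@](C)(CCCB2C3CCCC2CCC3)/C=C(\C)COC(=O)OC | intermediate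
20 | (2E,4S)-4-[2-acetyl-3,5,6-trimethoxy-4-(propan-2-yl)phenyl]-7-hydroxy-2,4-dimethylhept-2-en-1-yl methyl carbonate | CC(=O)c1c(OC)c(C(C)C)c(OC)c(OC)c1[C@@](C)(CCCO)/C=C(\C)COC(=O)OC | intermediate
21 | (4S,5E)-4-[2-acetyl-3,5,6-trimethoxy-4-(propan-2-yl)phenyl]-7-[(methoxycarbonyl)oxy]-4,6-dimethylhept-5-enoic acid | CC(=O)c1c(OC)c(C(C)C)c(OC)c(OC)c1[C@@](C)(CCC(=O)O)/C=C(\C)COC(=O)OC | intermediate
22 | methyl (4S,5E)-4-[2-acetyl-3,5,6-trimethoxy-4-(propan-2-yl)phenyl]-7-[(methoxycarbonyl)oxy]-4,6-dimethylhept-5-enoate | CC(=O)c1c(OC)c(C(C)C)c(OC)c(OC)c1[C@@](C)(CCC(=O)OC)/C=C(\C)COC(=O)OC | intermediate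
23 | lithium enolate of 22 (lithium 1-arylethen-1-olate) | [Li]OC(=C)c1c(OC)c(C(C)C)c(OC)c(OC)c1[C@@](C)(CCC(=O)OC)/C=C(\C)COC(=O)OC | intermediate
24 | methyl (4S,5E)-7-[(methoxycarbonyl)oxy]-4,6-dimethyl-4-[2,3,5-trimethoxy-4-(propan-2-yl)-6-{3-oxo-3-[2-(trimethylsilyl)ethoxy]propanoyl}phenyl]hept-5-enoate | C[Si](C)(C)CCOC(=O)CC(=O)c1c(OC)c(C(C)C)c(OC)c(OC)c1[C@@](C)(CCC(=O)OC)/C=C(\C)COC(=O)OC | intermediate
25 | 2-(trimethylsilyl)ethyl (2R,3S,4S)-5,6,8-trimethoxy-4-(3-methoxy-3-oxopropyl)-4-methyl-1-oxo-7-(propan-2-yl)-3-(prop-1-en-2-yl)-1,2,3,4-tetrahydronaphthalene-2-carboxylate | C=C(C)[C@@H]1[C@@H](C(=O)OCC[Si](C)(C)C)C(=O)c2c(OC)c(C(C)C)c(OC)c(OC)c2[C@@]1(C)CCC(=O)OC | intermediate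
26 | (2R,3S,4S)-5,6,8-trimethoxy-4-(3-methoxy-3-oxopropyl)-4-methyl-1-oxo-7-(propan-2-yl)-3-(prop-1-en-2-yl)-1,2,3,4-tetrahydronaphthalene-2-carboxylic acid | C=C(C)[C@@H]1[C@@H](C(=O)O)C(=O)c2c(OC)c(C(C)C)c(OC)c(OC)c2[C@@]1(C)CCC(=O)OC | intermediate
27 | methyl 3-[(1S,2S)-5,7,8-trimethoxy-1-methyl-4-oxo-6-(propan-2-yl)-2-(prop-1-en-2-yl)-1,2,3,4-tetrahydronaphthalen-1-yl]propanoate | C=C(C)[C@@H]1CC(=O)c2c(OC)c(C(C)C)c(OC)c(OC)c2[C@@]1(C)CCC(=O)OC | intermediate
28 | methyl 3-[(1S,2S)-7-methoxy-1-methyl-4,5,8-trioxo-6-(propan-2-yl)-2-(prop-1-en-2-yl)-1,2,3,4,5,8-hexahydronaphthalen-1-yl]propanoate | C=C(C)[C@@H]1CC(=O)C2=C(C(=O)C(OC)=C(C(C)C)C2=O)[C@@]1(C)CCC(=O)OC | intermediate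
29 | CNP0308749.1, methyl 3-[(1S,2S)-7-hydroxy-1-methyl-4,5,8-trioxo-6-(propan-2-yl)-2-(prop-1-en-2-yl)-1,2,3,4,5,8-hexahydronaphthalen-1-yl]propanoate | C=C(C)[C@@H]1CC(=O)C2=C(C(=O)C(O)=C(C(C)C)C2=O)[C@@]1(C)CCC(=O)OC | target

**Step count and risks**
Total step count: 18. Longest linear sequence: 18 steps, from 1,2,4-trimethoxybenzene; the route is fully linear and all other partners are purchased.

The three steps most likely to fail are steps 7, 15 and 10.

Step 7: the enamine carbon is flanked on both ortho positions (bromine and methoxy), so carbon–carbon bond formation may be slow and the facial discrimination by the phosphate may erode. The fallback sets out from 10. O-Acylation of its enolate (KOt-Bu, allyl chloroformate, THF, −78 °C) would give the allyl enol carbonate, prop-2-en-1-yl 2-[2-bromo-3,5,6-trimethoxy-4-(propan-2-yl)phenyl]prop-1-en-1-yl carbonate F1. With Pd2(dba)3 and a chiral diaminocyclohexane-derived bisphosphine, F1 should undergo decarboxylative asymmetric allylic alkylation, in which the enolate and the allylpalladium cation are generated as a contact ion pair and recombine at carbon. The fallback comes back to the route at 12.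

Step 15: the ligand may fail to override the weak bias of the C10 centre, so that the allylpalladium unit is attacked on the wrong face, or the reaction may stall at O-alkylation. The fallback sets out from 24 and changes the nucleophile. Bu4N[Ph3SiF2] first removes the 2-(trimethylsilyl)ethyl group to give the β-keto carboxylate, 3-{2-[(4S,5E)-1-methoxy-7-[(methoxycarbonyl)oxy]-4,6-dimethyl-1-oxohept-5-en-4-yl]-3,4,6-trimethoxy-5-(propan-2-yl)phenyl}-3-oxopropanoic acid F4, as its ammonium salt. In the presence of Pd2(dba)3 and a phosphinooxazoline ligand, F4 loses CO2 while the carbonate is ionised, and the non-stabilised C6 enolate closes ring B at C5 in a decarboxylative allylation of the Tsuji type, which has a different, ligand-dependent facial preference. The fallback comes back to the route at 27, one step later than the main line.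

Step 10: the crowded C8 aryllithium may be protonated by the amide or cyclise onto the allyl group before it is acylated. The fallback sets out from 15. The same dilithio species 16 is quenched with acetaldehyde, a smaller and faster electrophile, to give the diol, (2E,4S)-4-[2-(1-hydroxyethyl)-3,5,6-trimethoxy-4-(propan-2-yl)phenyl]-2,4-dimethylhepta-2,6-dien-1-ol F2. The primary allylic hydroxyl of F2 is selectively converted with ClCO2Me and pyridine into the carbonate, (2E,4S)-4-[2-(1-hydroxyethyl)-3,5,6-trimethoxy-4-(propan-2-yl)phenyl]-2,4-dimethylhepta-2,6-dien-1-yl methyl carbonate F3. Dess–Martin oxidation of the remaining hindered secondary benzylic alcohol then comes back to the route at 18.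

**Further compounds**
F1 | step 7 | prop-2-en-1-yl 2-[2-bromo-3,5,6-trimethoxy-4-(propan-2-yl)phenyl]prop-1-en-1-yl carbonate (E/Z mixture) | C=CCOC(=O)OC=C(C)c1c(Br)c(OC)c(C(C)C)c(OC)c1OC
F2 | step 10 | (2E,4S)-4-[2-(1-hydroxyethyl)-3,5,6-trimethoxy-4-(propan-2-yl)phenyl]-2,4-dimethylhepta-2,6-dien-1-ol (both carbinol epimers) | CC(O)c1c(OC)c(C(C)C)c(OC)c(OC)c1[C@@](C)(CC=C)/C=C(\C)CO
F3 | step 10 | (2E,4S)-4-[2-(1-hydroxyethyl)-3,5,6-trimethoxy-4-(propan-2-yl)phenyl]-2,4-dimethylhepta-2,6-dien-1-yl methyl carbonate (both carbinol epimers) | CC(O)c1c(OC)c(C(C)C)c(OC)c(OC)c1[C@@](C)(CC=C)/C=C(\C)COC(=O)OC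
F4 | step 15 | 3-{2-[(4S,5E)-1-methoxy-7-[(methoxycarbonyl)oxy]-4,6-dimethyl-1-oxohept-5-en-4-yl]-3,4,6-trimethoxy-5-(propan-2-yl)phenyl}-3-oxopropanoic acid | OC(=O)CC(=O)c1c(OC)c(C(C)C)c(OC)c(OC)c1[C@@](C)(CCC(=O)OC)/C=C(\C)COC(=O)OC
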